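**Plan**

1. Retrosynthesis: the C6–OH and the C17 aldehyde oxygen are removed first (γ‑hydroxylation of a silyl dienol ether; allylic oxidation of the C8 methyl). Ring B is then opened at C9–C10 and ring A at C4–C5 in one retro‑cyclization to the acyclic (2E,6E,10E)‑tetraene ester 8. Last, C13–C16 (Stille) and C11–C12 (dianion alkylation) are cut to farnesyl bromide, methyl acetoacetate and Bu3SnCH2OH.
2. Forward: the C20 chain with the finished side chain is joined first (steps 1–4). One proton‑initiated cascade then closes ring A (C1–C5, C10) and ring B (C5–C10) in this order (step 5). C17 and C6 are oxidised afterwards (steps 6–8).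
3. Enabling feature: the trans‑decalin (Me‑10 anti to H‑5 and H‑9, C‑11 equatorial, gem‑dimethyl C4, Δ7) is the imprint of a chair–chair folded head‑to‑tail triene C3=C4 / C5=C10 / C8=C9. The electron‑poor C13=C14 enoate cannot take part, so the cascade stops after ring B.
4. Stereochemistry: C5, C9, C10 are set relative to each other by the E alkenes in the chair–chair fold and absolutely by a chiral confined Brønsted acid. C6 comes from substrate control (oxygen enters on the face of H‑5, anti to the axial methyls on C10 and C4). The C13=C14 geometry comes from an (E)‑enol triflate and a stereoretentive coupling.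

Key step: step 5

Remark: labdane numbering (C1–C20) is used for all compounds, including the acyclic ones. Which antipode of the IDPi acid gives the (5R,9R,10R) series is assumed to be settled by testing both.

**Route**

Step 1
Reactants: 1 (2E,6E)-farnesyl bromide; 2 methyl acetoacetate
Product: 4 methyl (6E,10E)-7,11,15-trimethyl-3-oxohexadeca-6,10,14-trienoate, via acetoacetate dianion 3 (not isolated)
Conditions: 2, NaH, THF, 0 °C; n-BuLi, 0 °C; then 1, 0 °C → rt; 1 M HCl
Reagents that add atoms: none
Why: γ‑Alkylation of a β‑keto ester dianion at its more nucleophilic terminal carbon by SN2 on the primary allylic bromide should join C11–C12 without touching the E,E alkenes.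

Step 2
Reactants: 4 β‑keto ester
Product: 5 methyl (2E,6E,10E)-7,11,15-trimethyl-3-(trifluoromethanesulfonyloxy)hexadeca-2,6,10,14-tetraenoate (OTf trans to CO2Me)
Conditions: Tf2O, 25 % aq. Me4NOH, toluene, 5 °C
Reagents that add atoms: triflic anhydride, O=S(=O)(OS(=O)(=O)C(F)(F)F)C(F)(F)F
Why: Schotten–Baumann O‑triflation of the non‑chelated tetraalkylammonium enolate, which prefers the dipole‑minimised anti arrangement of its two oxygens, should give the (E)‑enol triflate and so fix the C13=C14 geometry.

Step 3
Reactants: 5 (E)-enol triflate; 6 (tributylstannyl)methanol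
Product: 7 methyl (2E,6E,10E)-3-(hydroxymethyl)-7,11,15-trimethylhexadeca-2,6,10,14-tetraenoate (CH2OH trans to CO2Me)
Conditions: Pd(PPh3)4 (5 mol %), LiCl, 1,4-dioxane, 90 °C
Reagents that add atoms: none
Why: Stille coupling (hydroxymethylation) of the electron‑poor vinyl triflate should transfer the α‑hydroxymethyl group in preference to butyl and retain the alkene geometry; the trans hydroxy ester cannot lactonise.

Step 4
Reactants: 7 allylic alcohol
Product: 8 methyl (2E,6E,10E)-3-(acetoxymethyl)-7,11,15-trimethylhexadeca-2,6,10,14-tetraenoate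
Conditions: Ac2O, pyridine, DMAP (cat.), CH2Cl2, 0 °C → rt
Reagents that add atoms: acetic anhydride, CC(=O)OC(C)=O
Why: Standard DMAP‑catalysed acetylation of the primary allylic alcohol gives the acid‑stable C16 acetate carried to the target.

Step 5
Reactants: 8 acyclic tetraene ester
Product: 9 methyl (13E)-16-acetoxy-ent-labda-7,13-dien-15-oate, (5R,9R,10R)
Conditions: confined chiral imidodiphosphorimidate (IDPi) Brønsted acid (3 mol %, antipode giving the 5R,9R,10R series), (CF3)3COH/CH2Cl2, −20 °C
Reagents that add atoms: none
Why: Proposed new method: the confined acid should protonate C‑3 of the terminal C3=C4 alkene enantioface‑selectively inside its anion pocket while the chair–chair folded chain collapses by anti additions, C‑5 adding to C‑4 (ring A), C‑9 adding to the C‑10 cation (ring B) and the C‑8 cation losing axial H‑7 to the counter‑anion to leave the Δ7 alkene. The closest known reaction types are the IDPi‑catalysed asymmetric cyclization of homofarnesol to ambrox and the superacid cyclization of polyprenyl esters to racemic drim‑7‑enes and labd‑7‑enes; new is the pairing of asymmetric protonation with elimination as the terminating event on an ester‑bearing tetraene. Both rings close in the cationic 6‑endo‑trig mode (Stork–Eschenmoser). For C‑5, C‑9 and C‑10 the relative configuration (trans fusion, H‑5 and H‑9 cis, C‑11 equatorial) follows from the E geometry of the C5=C10 and C8=C9 alkenes in the chair–chair transition state, and the absolute configuration from the catalyst antipode. The step needs initiation at the terminal alkene (only there is protonation assisted by π‑participation), a stop after ring B (C13=C14 is deactivated by the ester and CH2OAc groups) and regioselective loss of H‑7 (axial C–H aligned with the empty p orbital, no internal nucleophile within reach of C‑8).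

Step 6
Reactants: 9 ent-labda-7,13-diene ester
Product: 10 methyl (13E)-16-acetoxy-17-oxo-ent-labda-7,13-dien-15-oate, (5R,9S,10R)
Conditions: SeO2, wet 1,4-dioxane, 80 °C
Reagents that add atoms: selenium dioxide, O=[Se]=O
Why: Riley allylic oxidation (ene reaction, then [2,3] shift) should act only on the electron‑rich ring alkene and oxidise the methyl on its more substituted carbon (C17) to the conjugated aldehyde, as in drim‑7‑enes, while the enoate and its allylic CH2 groups are too electron‑poor to react.

Step 7
Reactants: 10 enal
Product: 11 methyl (13E)-16-acetoxy-17-(triethylsilyloxy)-ent-labda-6,8(17),13-trien-15-oate, (5R,9S,10S), silyloxy group syn to C‑9 expected (geometry of no consequence)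
Conditions: TESOTf, Et3N, CH2Cl2, −78 → 0 °C; used crude
Reagents that add atoms: triethylsilyl triflate, CC[Si](CC)(CC)OS(=O)(=O)C(F)(F)F
Why: Soft enolisation of the enal removes the only extended‑enolate proton (H‑6; H‑9 is cross‑conjugated) and gives the 1‑silyloxy diene, and the esters are not enolised under these conditions.

Step 8
Reactants: 11 silyl dienol ether
Product: 13 methyl (13E)-16-acetoxy-6-hydroxy-17-oxo-ent-labda-7,13-dien-15-oate, (5R,6R,9S,10S), via 6,7-epoxy silyl dienol ether 12 (not isolated)
Conditions: dimethyldioxirane (acetone solution), CH2Cl2, −78 → −40 °C; then 10 % aq. citric acid, THF, 0 °C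
Reagents that add atoms: dimethyldioxirane, CC1(C)OO1
Why: Vinylogous Rubottom oxidation: electrophilic oxygen should add to the distal C6=C7 bond on the face of H‑5 (anti to the axial methyls on C10 and C4), and opening of the epoxide by the silyl enol ether gives the γ‑hydroxy enal with the 6‑OH equatorial and cis to H‑5.

**Compound list**

1 | (2E,6E)-farnesyl bromide | CC(C)=CCC/C(C)=C/CC/C(C)=C/CBr | starting material
2 | methyl acetoacetate | COC(=O)CC(C)=O | starting material
3 | methyl acetoacetate dianion (sodium lithium salt) | [Na+].[Li+].C=C([O-])C=C([O-])OC | intermediate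
4 | methyl (6E,10E)-7,11,15-trimethyl-3-oxohexadeca-6,10,14-trienoate | COC(=O)CC(=O)CC/C=C(\C)CC/C=C(\C)CCC=C(C)C | intermediate
5 | methyl (2E,6E,10E)-7,11,15-trimethyl-3-(trifluoromethanesulfonyloxy)hexadeca-2,6,10,14-tetraenoate | COC(=O)/C=C(\CC/C=C(\C)CC/C=C(\C)CCC=C(C)C)OS(=O)(=O)C(F)(F)F | intermediate
6 | (tributylstannyl)methanol | CCCC[Sn](CO)(CCCC)CCCC | starting material
7 | methyl (2E,6E,10E)-3-(hydroxymethyl)-7,11,15-trimethylhexadeca-2,6,10,14-tetraenoate | COC(=O)/C=C(\CC/C=C(\C)CC/C=C(\C)CCC=C(C)C)CO | intermediate
8 | methyl (2E,6E,10E)-3-(acetoxymethyl)-7,11,15-trimethylhexadeca-2,6,10,14-tetraenoate | COC(=O)/C=C(\CC/C=C(\C)CC/C=C(\C)CCC=C(C)C)COC(C)=O | intermediate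
9 | methyl (13E)-16-acetoxy-ent-labda-7,13-dien-15-oate, (5R,9R,10R); methyl (2E)-3-(acetoxymethyl)-5-[(1R,4aR,8aR)-2,5,5,8a-tetramethyl-1,4,4a,5,6,7,8,8a-octahydronaphthalen-1-yl]pent-2-enoate | COC(=O)/C=C(\CC[C@@H]1C(C)=CC[C@@H]2C(C)(C)CCC[C@@]12C)COC(C)=O | intermediate
10 | methyl (13E)-16-acetoxy-17-oxo-ent-labda-7,13-dien-15-oate, (5R,9S,10R) | COC(=O)/C=C(\CC[C@@H]1C(C=O)=CC[C@@H]2C(C)(C)CCC[C@@]12C)COC(C)=O | intermediate
11 | methyl (13E)-16-acetoxy-17-(triethylsilyloxy)-ent-labda-6,8(17),13-trien-15-oate, (5R,9S,10S) | COC(=O)/C=C(\CC[C@@H]1/C(=C\O[Si](CC)(CC)CC)C=C[C@@H]2C(C)(C)CCC[C@@]12C)COC(C)=O | intermediate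
12 | 6,7-epoxide of 11 on the face of H‑5, (5R,6S,7R,9S,10S) | COC(=O)/C=C(\CC[C@@H]1/C(=C\O[Si](CC)(CC)CC)[C@H]3O[C@H]3[C@@H]2C(C)(C)CCC[C@@]12C)COC(C)=O | intermediate
13 | methyl (13E)-16-acetoxy-6-hydroxy-17-oxo-ent-labda-7,13-dien-15-oate, (5R,6R,9S,10S); methyl (2E)-3-(acetoxymethyl)-5-[(1S,4R,4aR,8aS)-2-formyl-4-hydroxy-5,5,8a-trimethyl-1,4,4a,5,6,7,8,8a-octahydronaphthalen-1-yl]pent-2-enoate | COC(=O)/C=C(\CC[C@@H]1C(C=O)=C[C@@H](O)[C@@H]2C(C)(C)CCC[C@@]12C)COC(C)=O | target

**Step count and risks**

Total step count: 8. Longest linear sequence: 8 steps (1 → 13).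

Steps most likely to fail:

Step 5 (Proposed new method). The terminating deprotonation may lose regiocontrol (exocyclic or tetrasubstituted alkene isomers). The cascade may stop after ring A. Without a hydroxyl anchor the enantiofacial discrimination in the protonation may be low. Fallback with known chemistry, setting out from 8: superacid cyclization (FSO3H, 2‑nitropropane, −78 °C, Et3N quench), the established protocol for polyprenyl esters that ends by loss of H‑7, should give the racemic labda‑7,13‑diene ester F1. Preparative chromatography on a chiral stationary phase then separates the enantiomers and the route is rejoined at 9.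

Step 8. Oxygen transfer may compete at the enol ether bond C8=C17 (α‑hydroxylation). Facial discrimination at C6 may be incomplete, and the γ‑hydroxy enal may dehydrate to the dienal. The equatorial 6‑alcohol should be the thermodynamic epimer, reachable through the dienol, which limits the facial‑selectivity problem. Fallback, setting out from 11: N‑bromosuccinimide (THF, −78 °C) should deliver bromine to C‑6 of the silyloxy diene on the open face and give the 6‑bromo enal F2. Silver‑assisted hydrolysis (AgBF4, 2,6‑lutidine, aqueous acetone, 0 °C) through the C6–C7–C8 allyl cation, with water entering again from the open face, then leads directly to 13.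

Step 3. Transmetalation of the sp3 hydroxymethyl group may be slow, so that butyl transfer, protodestannylation or erosion of the alkene geometry at 90 °C take over. Fallback, setting out from 1 and bypassing steps 1–3: alkylation of 3‑lithio‑1‑(trimethylsilyl)propyne with 1 (THF, −78 °C) gives the silyl enyne F3. MeLi·LiBr followed by methyl chloroformate converts it into the ynoate F4. Copper‑mediated syn addition of (isopropoxydimethylsilyl)methylmagnesium chloride (CuBr·SMe2, THF, −78 °C, cold quench) places the silylmethyl group trans to the ester in the allylsilane F5. Tamao oxidation (H2O2, KF, KHCO3, THF/MeOH) then gives 7.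

**Further compounds**

F1 | step 5 | racemic methyl (13E)-16-acetoxylabda-7,13-dien-15-oate (9 and its enantiomer) | COC(=O)/C=C(\CC[C@@H]1C(C)=CC[C@@H]2C(C)(C)CCC[C@@]12C)COC(C)=O.COC(=O)/C=C(\CC[C@H]1C(C)=CC[C@H]2C(C)(C)CCC[C@]12C)COC(C)=O
F2 | step 8 | methyl (13E)-16-acetoxy-6-bromo-17-oxo-ent-labda-7,13-dien-15-oate (Br cis to H‑5) | COC(=O)/C=C(\CC[C@@H]1C(C=O)=C[C@@H](Br)[C@@H]2C(C)(C)CCC[C@@]12C)COC(C)=O
F3 | step 3 | (5E,9E)-trimethyl(6,10,14-trimethylpentadeca-5,9,13-trien-1-yn-1-yl)silane | C[Si](C)(C)C#CCC/C=C(\C)CC/C=C(\C)CCC=C(C)C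
F4 | step 3 | methyl (6E,10E)-7,11,15-trimethylhexadeca-6,10,14-trien-2-ynoate | COC(=O)C#CCC/C=C(\C)CC/C=C(\C)CCC=C(C)C
F5 | step 3 | methyl (2E,6E,10E)-3-{[isopropoxy(dimethyl)silyl]methyl}-7,11,15-trimethylhexadeca-2,6,10,14-tetraenoate (silylmethyl trans to CO2Me) | COC(=O)/C=C(\CC/C=C(\C)CC/C=C(\C)CCC=C(C)C)C[Si](C)(C)OC(C)C
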